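**Retrosynthetic overview**

- The route rests on one feature of the flavan: O1 joins C8a of ring A to C2, and C2 also carries ring B. The O1–C2 bond can therefore begin as the ester bond of an aryl 3,5-dimethoxybenzoate, with C2 as the carbonyl carbon.
- Last disconnection: the C2–H bond, by enantioselective ionic reduction of the C2=C3 enol ether of a 4H-chromene, followed by removal of the MOM groups on O5 and O7.
- Key disconnection: C2=C3, by ring-closing carbonyl olefination between the ester carbonyl and the inner carbon of an allyl group on C4a. This closes ring C, the only ring that is made.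
- Earlier disconnections on phloroglucinol: the ester C–O bond (acylation), C4a–C4 (Claisen rearrangement of an O-allyl ether to either of two equivalent ortho carbons) and C6–prenyl (ortho-lithiation between two OMOM groups).
- Ring order: rings A and B are bought (phloroglucinol, 3,5-dimethoxybenzoyl chloride); ring C is formed in step 7.

Key step: step 7

Assumption: flavan numbering (O1, C2 to C4, C4a, C5 to C8, C8a) is used, and the target is 2R. In step 8, the sense of induction of the ion-pair reduction cannot be predicted with confidence, so the acid enantiomer that gives the 2R product would be chosen from a first run.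

**Route**

Step 1
Reactants: 1 phloroglucinol
Product: 2 3,5-bis(methoxymethoxy)phenol
Conditions: MOMCl (2.1 equiv), i-Pr2NEt, CH2Cl2/DMF, 0 °C to rt; chromatography
Reagents that add atoms: chloromethyl methyl ether (MOMCl), COCCl
Why: O-alkylation of the symmetric triphenol with two equivalents of MOMCl (Williamson-type acetal ether formation) is statistical but should give the bis-ether as the main fraction, with the mono- and tris-ethers separable and recyclable.

Step 2
Reactants: 2 3,5-bis(methoxymethoxy)phenol
Product: 3 [3,5-bis(methoxymethoxy)phenoxy]triisopropylsilane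
Conditions: TIPSCl, imidazole, DMF, rt
Reagents that add atoms: triisopropylsilyl chloride (TIPSCl), CC(C)[Si](Cl)(C(C)C)C(C)C
Why: routine O-silylation of the free phenol, giving a bulky, non-coordinating ether that survives n-BuLi and steers the next lithiation away from its own ortho positions.

Step 3
Reactants: 3 [3,5-bis(methoxymethoxy)phenoxy]triisopropylsilane; 4 prenyl bromide
Product: 6 [3,5-bis(methoxymethoxy)-4-(3-methylbut-2-en-1-yl)phenoxy]triisopropylsilane, via aryllithium 5 (not isolated)
Conditions: n-BuLi, THF, 0 °C; CuI (10 mol %), 4, −78 °C to rt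
Reagents that add atoms: none
Why: directed ortho-metalation should occur at the C–H flanked by the two chelating OMOM groups, and copper-catalysed allylic substitution of the aryllithium at the primary carbon of prenyl bromide should give the linear prenyl arene.

Step 4
Reactants: 6 [3,5-bis(methoxymethoxy)-4-(3-methylbut-2-en-1-yl)phenoxy]triisopropylsilane; 7 allyl bromide
Product: 9 5-(allyloxy)-1,3-bis(methoxymethoxy)-2-(3-methylbut-2-en-1-yl)benzene, via phenoxide 8 (not isolated)
Conditions: Bu4NF, THF, 0 °C; then 7, rt
Reagents that add atoms: none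
Why: fluoride cleaves the aryl silyl ether to a tetrabutylammonium phenoxide, which should undergo Williamson O-allylation in the same flask.

Step 5
Reactants: 9 5-(allyloxy)-1,3-bis(methoxymethoxy)-2-(3-methylbut-2-en-1-yl)benzene
Product: 10 2-allyl-3,5-bis(methoxymethoxy)-4-(3-methylbut-2-en-1-yl)phenol
Conditions: PhNEt2, 190 °C, sealed tube
Reagents that add atoms: none
Why: aromatic Claisen rearrangement ([3,3] shift, then tautomerisation) can only go to the two symmetry-equivalent ortho carbons because the para position carries the prenyl group, and the basic solvent protects the MOM acetals.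

Step 6
Reactants: 10 2-allyl-3,5-bis(methoxymethoxy)-4-(3-methylbut-2-en-1-yl)phenol; 11 3,5-dimethoxybenzoyl chloride
Product: 12 2-allyl-3,5-bis(methoxymethoxy)-4-(3-methylbut-2-en-1-yl)phenyl 3,5-dimethoxybenzoate
Conditions: Et3N, DMAP (cat.), CH2Cl2, 0 °C to rt
Reagents that add atoms: none
Why: DMAP-catalysed acylation of the hindered phenol with the acid chloride forms the O1–C2 bond as an ester without touching the other groups.

Step 7
Reactants: 12 2-allyl-3,5-bis(methoxymethoxy)-4-(3-methylbut-2-en-1-yl)phenyl 3,5-dimethoxybenzoate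
Product: 14 2-(3,5-dimethoxyphenyl)-5,7-bis(methoxymethoxy)-6-(3-methylbut-2-en-1-yl)-4H-chromene, via C3 titanium alkylidene 13 (not isolated)
Conditions: TiCl4, TMEDA, THF, 0 °C; Zn dust, PbCl2 (cat.), rt; then 12, CH3CHBr2, THF/CH2Cl2, 65 °C; aq K2CO3 work-up; Et3N-deactivated SiO2
Reagents that add atoms: none
Why: Zn reduction of TiCl4·TMEDA in the presence of CH3CHBr2 gives a titanium ethylidene, which exchanges by [2+2]/retro-[2+2] with the monosubstituted allyl alkene (propene leaves) to place a titanium alkylidene on C3 (13); this adds across the neighbouring ester C=O to an oxatitanacyclobutane that collapses to the C2=C3 enol ether and a titanium oxo species. The closest known reaction type is the olefinic-ester cyclisation with the Takai–Utimoto reagent (a ring-closing carbonyl–olefin metathesis), and titanium-carbene olefination of aryl benzoates is itself standard (Tebbe methylenation). Ring C closes as a six-membered ring by intramolecular [2+2] of the C3 alkylidene on the C2 carbonyl, with C4, C4a, C8a and O1 as the existing tether and both new sp2 carbons inside the ring. No stereocentre is formed. The step needs the terminal alkene to react ahead of the trisubstituted prenyl alkene, and the ester ahead of the MOM acetals and aryl methyl ethers; the bulk of the TMEDA-ligated alkylidene should secure the first, and the nucleophilic carbene character together with TMEDA masking of the Lewis-acidic titanium and zinc halides should secure the second. The enol ether is acid-labile, hence the basic work-up and deactivated silica.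

Step 8
Reactants: 14 2-(3,5-dimethoxyphenyl)-5,7-bis(methoxymethoxy)-6-(3-methylbut-2-en-1-yl)-4H-chromene
Product: 16 (2R)-2-(3,5-dimethoxyphenyl)-5,7-bis(methoxymethoxy)-6-(3-methylbut-2-en-1-yl)-3,4-dihydro-2H-chromene, via C2 oxocarbenium phosphate 15 (not isolated)
Conditions: TRIP [3,3'-bis(2,4,6-triisopropylphenyl)-1,1'-binaphthyl-2,2'-diyl hydrogen phosphate] (10 mol %, enantiomer chosen for 16), Hantzsch ester (diethyl 2,6-dimethyl-1,4-dihydropyridine-3,5-dicarboxylate, 1.3 equiv), 5 Å MS, toluene, 0 °C to rt
Reagents that add atoms: none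
Why: Proposed new method: the phosphoric acid should protonate the electron-rich 2-aryl enol ether at C3 to give the flat C2 oxocarbenium ion as a contact ion pair with the chiral phosphate (15), and the Hantzsch ester should then deliver hydride to the C2 face left open by the 3,3'-aryl groups of the counter-anion, which sets the 2R centre (asymmetric counter-anion-directed transfer hydrogenation); the closest known reaction types are the chiral phosphoric acid/Hantzsch ester transfer hydrogenation of C=N bonds and the chiral-phosphate-controlled Hantzsch ester reduction of benzopyrylium and isochromenylium ions, and this ionic hydrogenation should leave the isolated prenyl alkene and the MOM acetals untouched.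

Step 9
Reactants: 16 (2R)-2-(3,5-dimethoxyphenyl)-5,7-bis(methoxymethoxy)-6-(3-methylbut-2-en-1-yl)-3,4-dihydro-2H-chromene
Product: 17 (2R)-2-(3,5-dimethoxyphenyl)-6-(3-methylbut-2-en-1-yl)-3,4-dihydro-2H-chromene-5,7-diol
Conditions: HCl (1 M in MeOH), rt to 40 °C, stopped at full conversion
Reagents that add atoms: none
Why: acid-catalysed transacetalisation passes both methoxymethyl groups to methanol under conditions mild enough for the prenyl alkene and the C2 benzylic ether, whose 3,5-dimethoxyphenyl group stabilises a C2 cation only weakly.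

**Compound list**

1 | phloroglucinol (benzene-1,3,5-triol) | Oc1cc(O)cc(O)c1 | starting material
2 | 3,5-bis(methoxymethoxy)phenol | COCOc1cc(O)cc(OCOC)c1 | intermediate
3 | [3,5-bis(methoxymethoxy)phenoxy]triisopropylsilane | COCOc1cc(O[Si](C(C)C)(C(C)C)C(C)C)cc(OCOC)c1 | intermediate
4 | prenyl bromide (1-bromo-3-methylbut-2-ene) | CC(C)=CCBr | starting material
5 | 2,6-bis(methoxymethoxy)-4-(triisopropylsilyloxy)phenyllithium | [Li]c1c(OCOC)cc(O[Si](C(C)C)(C(C)C)C(C)C)cc1OCOC | intermediate
6 | [3,5-bis(methoxymethoxy)-4-(3-methylbut-2-en-1-yl)phenoxy]triisopropylsilane | CC(C)=CCc1c(OCOC)cc(O[Si](C(C)C)(C(C)C)C(C)C)cc1OCOC | intermediate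
7 | allyl bromide (3-bromoprop-1-ene) | C=CCBr | starting material
8 | tetrabutylammonium 3,5-bis(methoxymethoxy)-4-(3-methylbut-2-en-1-yl)phenoxide | CCCC[N+](CCCC)(CCCC)CCCC.[O-]c1cc(OCOC)c(CC=C(C)C)c(OCOC)c1 | intermediate
9 | 5-(allyloxy)-1,3-bis(methoxymethoxy)-2-(3-methylbut-2-en-1-yl)benzene | C=CCOc1cc(OCOC)c(CC=C(C)C)c(OCOC)c1 | intermediate
10 | 2-allyl-3,5-bis(methoxymethoxy)-4-(3-methylbut-2-en-1-yl)phenol | Oc1cc(OCOC)c(CC=C(C)C)c(OCOC)c1CC=C | intermediate
11 | 3,5-dimethoxybenzoyl chloride | COc1cc(OC)cc(C(=O)Cl)c1 | starting material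
12 | 2-allyl-3,5-bis(methoxymethoxy)-4-(3-methylbut-2-en-1-yl)phenyl 3,5-dimethoxybenzoate | COc1cc(OC)cc(C(=O)Oc2cc(OCOC)c(CC=C(C)C)c(OCOC)c2CC=C)c1 | intermediate
13 | titanium alkylidene at C3 of ester 12, the terminal CH2 replaced by TiCl2 (TMEDA ligand not drawn) | COc1cc(OC)cc(C(=O)Oc2cc(OCOC)c(CC=C(C)C)c(OCOC)c2CC=[Ti](Cl)Cl)c1 | intermediate
14 | 2-(3,5-dimethoxyphenyl)-5,7-bis(methoxymethoxy)-6-(3-methylbut-2-en-1-yl)-4H-chromene | COc1cc(OC)cc(C2=CCc3c(cc(OCOC)c(CC=C(C)C)c3OCOC)O2)c1 | intermediate
15 | 2-(3,5-dimethoxyphenyl)-5,7-bis(methoxymethoxy)-6-(3-methylbut-2-en-1-yl)-3,4-dihydrochromenylium TRIP phosphate ion pair (the axial configuration of the binaphthyl is not given in the SMILES) | COc1cc(OC)cc(C2=[O+]c3cc(OCOC)c(CC=C(C)C)c(OCOC)c3CC2)c1.CC(C)c1cc(C(C)C)c(-c2cc3ccccc3c3c2OP(=O)([O-])Oc2c(-c4c(C(C)C)cc(C(C)C)cc4C(C)C)cc4ccccc4c2-3)c(C(C)C)c1 | intermediate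
16 | (2R)-2-(3,5-dimethoxyphenyl)-5,7-bis(methoxymethoxy)-6-(3-methylbut-2-en-1-yl)-3,4-dihydro-2H-chromene | COc1cc(OC)cc([C@H]2CCc3c(cc(OCOC)c(CC=C(C)C)c3OCOC)O2)c1 | intermediate
17 | (2R)-2-(3,5-dimethoxyphenyl)-6-(3-methylbut-2-en-1-yl)-3,4-dihydro-2H-chromene-5,7-diol (CNP0147692.1) | COc1cc(OC)cc([C@H]2CCc3c(cc(O)c(CC=C(C)C)c3O)O2)c1 | target

**Step count**

Total steps: 9. Longest linear sequence: 9 steps (1 to 17).

**Steps most likely to fail, with fallbacks**

1. Step 8 (proposed new method). The ion pair may not discriminate the two faces of C2, giving poor enantioselectivity. Protonation may also be too slow for turnover, or adventitious water may hydrate the cation and open the ring. The fallback uses known chemistry and sets out from 14: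
 - Mild hydrolysis of the enol ether (oxalic acid, wet THF, rt) should give the keto phenol 1-(3,5-dimethoxyphenyl)-3-[6-hydroxy-2,4-bis(methoxymethoxy)-3-(3-methylbut-2-en-1-yl)phenyl]propan-1-one F1.
 - Noyori asymmetric transfer hydrogenation of the aryl ketone with RuCl(p-cymene)[(S,S)-TsDPEN] in HCO2H/Et3N should give (1S)-1-(3,5-dimethoxyphenyl)-3-[6-hydroxy-2,4-bis(methoxymethoxy)-3-(3-methylbut-2-en-1-yl)phenyl]propan-1-ol F2.
 - Intramolecular Mitsunobu etherification (PPh3, DIAD, THF, 0 °C) should close the O1–C2 bond with inversion, coming back to the route at 16.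

2. Step 7 (key step). Ethylidenation of the carbonyl may outrun the alkene exchange, so that the ring does not close. The allyl alkene, hindered by its two ortho substituents, may fail to engage the titanium alkylidene. The Lewis-acidic metal halides may also strip a MOM group. The fallback sets out from 12:
 - Methylenation of the ester with the Tebbe reagent Cp2Ti(μ-CH2)(μ-Cl)AlMe2 (THF/toluene, pyridine, −40 °C to rt) should give 2-allyl-3,5-bis(methoxymethoxy)-4-(3-methylbut-2-en-1-yl)phenyl 1-(3,5-dimethoxyphenyl)ethenyl ether F3.
 - Enol ether–olefin ring-closing metathesis with the second-generation Grubbs catalyst RuCl2(=CHPh)(H2IMes)(PCy3) (toluene, 70 °C) should then close ring C, coming back to the route at 14. The prenyl alkene cannot reach either reacting carbon.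

3. Step 9. Once the phenols at C5 and C7 are free, acid may add one of them across the prenyl double bond, closing an extra dimethylpyran ring. Prolonged acid could also ionise the C2–O1 bond and erode the enantiomeric purity. The fallback sets out from 16 and avoids protic acid:
 - TMSOTf with 2,2'-bipyridyl (CH2Cl2, 0 °C to rt) should exchange the aryl MOM ethers for silyl ethers, giving (2R)-2-(3,5-dimethoxyphenyl)-6-(3-methylbut-2-en-1-yl)-5,7-bis(trimethylsilyloxy)-3,4-dihydro-2H-chromene F4.
 - Neutral hydrolysis (H2O, or K2CO3 in MeOH, rt) should then free the phenols, coming back to the route at 17.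

**Further compounds**

F1 | step 8 | 1-(3,5-dimethoxyphenyl)-3-[6-hydroxy-2,4-bis(methoxymethoxy)-3-(3-methylbut-2-en-1-yl)phenyl]propan-1-one | COc1cc(OC)cc(C(=O)CCc2c(O)cc(OCOC)c(CC=C(C)C)c2OCOC)c1
F2 | step 8 | (1S)-1-(3,5-dimethoxyphenyl)-3-[6-hydroxy-2,4-bis(methoxymethoxy)-3-(3-methylbut-2-en-1-yl)phenyl]propan-1-ol | COc1cc(OC)cc([C@@H](O)CCc2c(O)cc(OCOC)c(CC=C(C)C)c2OCOC)c1
F3 | step 7 | 2-allyl-3,5-bis(methoxymethoxy)-4-(3-methylbut-2-en-1-yl)phenyl 1-(3,5-dimethoxyphenyl)ethenyl ether | COc1cc(OC)cc(C(=C)Oc2cc(OCOC)c(CC=C(C)C)c(OCOC)c2CC=C)c1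
F4 | step 9 | (2R)-2-(3,5-dimethoxyphenyl)-6-(3-methylbut-2-en-1-yl)-5,7-bis(trimethylsilyloxy)-3,4-dihydro-2H-chromene | COc1cc(OC)cc([C@H]2CCc3c(cc(O[Si](C)(C)C)c(CC=C(C)C)c3O[Si](C)(C)C)O2)c1
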